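Each flask ran 1.0 h, and the flasks differed in how fast their charges went in.

| flask | first end groups | second end groups | time | remark |
|---|---|---|---|---|
| blue | 0.50 M | 0.900 equiv | 1.0 h | everything together at the start |
| red | 0.50 M | 0.900 equiv (fed, over 50 min) | 1.0 h | all else is in the flask from the start; the feed brings no volume worth counting |
| teal | 0.50 M (fed, over 50 min) | 0.900 equiv | 1.0 h | all else is in the flask from the start; the feed brings no volume worth counting |
| amber | 0.50 M | 0.900 equiv (fed, over 5.0 min) | 1.0 h | all else is in the flask from the start; the feed brings no volume worth counting |

    first end groups + second end groups → links (k1 = 0.0030 M⁻¹ s⁻¹)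
    first end groups + second end groups → rings, rate k2*[first end groups] as long as [second end groups] is above zero (k2 = 0.0014 s⁻¹)
    first end groups + links → side product (k3 = 0.0015 M⁻¹ s⁻¹)
    second end groups → decomposed reagent (k4 = 0.0028 s⁻¹)

- a species is counted by the first end groups in it: one side product counts as two
- run time (blue): 1.0 h

1. the flask with the highest amount of rings, in percent of the first end groups charged ("all alike" if they lie within 1.5 percentage points) (blue / red / teal / amber / all alike)
2. final rings, as a percentage of the first end groups charged, in blue
3. final rings, as a percentage of the first end groups charged, in red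
4. final rings, as a percentage of the first end groups charged, in teal
5. final rings, as a percentage of the first end groups charged, in amber

I kept the books on second end groups, the limiting reagent, in red. Its feed brought 0.450 M at 1.50 × 10⁻⁴ M s⁻¹. The ring step takes second end groups at its constant times [first end groups], however little of them stands there, and it began at 7.00 × 10⁻⁴ M s⁻¹, more than the feed brought. So I asked where the two rates meet and called that [first end groups] the takeover level:

takeover level = 1.50 × 10⁻⁴ M s⁻¹ / 0.0014 s⁻¹ = 0.107 M

Entry one, rings until the takeover level, reached after 43.7 min, before the feed ended. I assumed nothing went to links or decomposed reagent here: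

0.50 M − 0.107 M = 0.393 M

Entry two, rings during the last 6.35 min of feed, with [first end groups] now falling by the ring step:

0.107 M × (1 − exp(−0.0014 s⁻¹ × 6.35 min)) = 0.0443 M

Entry three, the pile still unbooked at the end of the feed, open to rings, links and decomposition:

0.450 M − 0.393 M − 0.0443 M = 0.0129 M

The books closed with red's rings between 87.4% and 90.0%. In blue the whole charge stood from the start, and its second end groups had a half-life of 4.13 min against decomposition, shorter than the 10.7 min the ring step needs for them at 7.00 × 10⁻⁴ M s⁻¹. In teal the second end groups stood from the start with that same half-life, while [first end groups] began at zero. After that half-life teal's feed had brought 0.0413 M of first end groups, and even that much gave the ring step 5.78 × 10⁻⁵ M s⁻¹, less than 7.00 × 10⁻⁴ M s⁻¹. Amber's feed ran at 0.00150 M s⁻¹, above 7.00 × 10⁻⁴ M s⁻¹. I put red first.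

The forecast also named red, with blue 39.5% (37.5% to 41.5%), red 89% (86.5% to 90.5%), teal 12.5% (11.5% to 13.5%) and amber 53.7% (51.5% to 56%). Of red, with B for second end groups, it wrote: “B stays near zero, so nearly all fed B becomes rings”.

The simulation gave blue 39.1%, red 88.7%, teal 12.7% and amber 53.3%, so red stood highest, inside my bracket. At 0.500 h, red's [first end groups] of 0.230 M lay above the takeover level, with 0.00869% of its second end groups standing. At 0.833 h, it lay below, at 0.0638 M, with 2.04% standing. Amber's feed ran ten times as fast, so its takeover level was 1.07 M, above the 0.50 M charged. At 0.0833 h, 38.3% of amber's second end groups stood in the flask, and its decomposed reagent finished at 0.137 M, against 0.00582 M in red.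

Its constants were chosen freely; no experiment stands behind them.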